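**Plan**

Numbering (germacrane): ring C1–C10 with C1=C10 (C14 methyl) and C4=C5 (C15H2OH on C4); C6 bears the ester; the lactone C8–O–C12(=O)–C11(=C13) is trans-fused at C7–C8; the 4-ene is Z only by the sequence rule, C3 and C6 being trans across it.
Retrosynthetic cuts in order: the O6–acyl bond and the two silyl ethers; C11=C13; the ring bond C5–C6 (C5 alkenyl iodide plus C6 aldehyde); C7–C8 with the lactone C–O bond (aldol, then lactonization); C3–C4 and C1–C2 of the open chain.
Enabling feature: C5 is a vinylic CH between C4, which holds C15–O cis to C6, and the carbinol C6 on C7 of the five-membered lactone; a Z-iodoalkene (iodine cis to C15–O) can therefore add as an alkenylchromium to a C6 aldehyde and close the ten-membered ring with the C4=C5 geometry already fixed.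
Forward order: open chain C8 to C5 with both trisubstituted alkenes, then the lactone ring, then the ten-membered ring, then C13, the side-chain ester and desilylation.
Stereochemistry: C7 and C8 from an oxazolidinone-controlled syn-aldol reaction; C6 from the ring closure under control of C7; C1=C10 from syn-carboalumination; C4=C5 from anti-carbomagnesiation/iodination and retention in the coupling; side-chain alkene from a stabilized Wittig reaction.

Key step: step 11

**Step 1**
Reactants: 1 tert-butyl(but-3-yn-1-yloxy)dimethylsilane; 2 oxirane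
Product: 5 (3E)-6-[(tert-butyldimethylsilyl)oxy]-4-methylhex-3-en-1-ol, via alkenyldimethylalane 3 (not isolated), via lithium alkenylalanate 4 (not isolated)
Conditions: AlMe3, Cp2ZrCl2 (20 mol %), CH2Cl2, 0 °C to rt; solvent exchanged for hexane/THF; n-BuLi, −78 °C; 2, −78 °C to rt
Reagents that add atoms: trimethylaluminium C[Al](C)C
Why: Zirconium-catalysed syn-carboalumination (Negishi carboalumination) should put the methyl group on the internal alkyne carbon and aluminium on the terminal one, and the derived alanate should open oxirane with retention at the alkenyl carbon, so that C2 and C9 end trans across C1=C10 (E).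

**Step 2**
Reactants: 5 (3E)-6-[(tert-butyldimethylsilyl)oxy]-4-methylhex-3-en-1-ol
Product: 6 tert-butyl{[(3E)-6-bromo-3-methylhex-3-en-1-yl]oxy}dimethylsilane
Conditions: CBr4, PPh3, 2,6-lutidine, CH2Cl2, 0 °C
Reagents that add atoms: carbon tetrabromide BrC(Br)(Br)Br
Why: Appel bromination should convert the primary alcohol into the bromide under neutral conditions that spare the silyl ether and the trisubstituted alkene.

**Step 3**
Reactants: 6 tert-butyl{[(3E)-6-bromo-3-methylhex-3-en-1-yl]oxy}dimethylsilane; 7 prop-2-yn-1-ol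
Product: 10 (2Z,5E)-8-[(tert-butyldimethylsilyl)oxy]-2-(iodomethylidene)-6-methyloct-5-en-1-ol, via Grignard reagent 8 (not isolated), via alkenylmagnesium chelate 9 (not isolated)
Conditions: Mg, THF, rt; then 7 (1.5 equiv, pre-treated with EtMgBr, 1.5 equiv, 0 °C), CuI (10 mol %), THF, 0 °C to rt; then iodine, −20 °C to rt
Reagents that add atoms: iodine [I][I]
Why: Copper-catalysed anti-carbomagnesiation of the magnesium propargyl alkoxide should deliver the alkyl group to C4 and magnesium to C5 within the five-membered chelate 9, and iodinolysis with retention should leave iodine cis to C15–O (Z), the geometry that later becomes the ring-trans C4=C5 bond.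

**Step 4**
Reactants: 10 (2Z,5E)-8-[(tert-butyldimethylsilyl)oxy]-2-(iodomethylidene)-6-methyloct-5-en-1-ol
Product: 11 tert-butyl{[(2Z,5E)-8-[(tert-butyldimethylsilyl)oxy]-2-(iodomethylidene)-6-methyloct-5-en-1-yl]oxy}diphenylsilane
Conditions: TBDPSCl, imidazole, DMF, rt
Reagents that add atoms: tert-butyl(chloro)diphenylsilane CC(C)(C)[Si](Cl)(c1ccccc1)c1ccccc1
Why: Silylation of the primary allylic alcohol with a silyl chloride and imidazole should give an ether that is stable to the mild acid, oxidants, borohydride and chromium reagents of the following steps.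

**Step 5**
Reactants: 11 tert-butyl{[(2Z,5E)-8-[(tert-butyldimethylsilyl)oxy]-2-(iodomethylidene)-6-methyloct-5-en-1-yl]oxy}diphenylsilane
Product: 12 (3E,7Z)-7-{[(tert-butyldiphenylsilyl)oxy]methyl}-8-iodo-3-methylocta-3,7-dien-1-ol
Conditions: CSA (10 mol %), MeOH/CH2Cl2, 0 °C
Reagents that add atoms: none
Why: Acid-catalysed methanolysis should remove the primary tert-butyldimethylsilyl group much faster than the bulkier tert-butyldiphenylsilyl group (selective desilylation).

**Step 6**
Reactants: 12 (3E,7Z)-7-{[(tert-butyldiphenylsilyl)oxy]methyl}-8-iodo-3-methylocta-3,7-dien-1-ol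
Product: 13 (3E,7Z)-7-{[(tert-butyldiphenylsilyl)oxy]methyl}-8-iodo-3-methylocta-3,7-dienal
Conditions: Dess–Martin periodinane, NaHCO3, CH2Cl2, 0 °C; used at once
Reagents that add atoms: none
Why: Dess–Martin oxidation under bicarbonate buffer should give the β,γ-unsaturated aldehyde without acid or base able to move the C1=C10 bond into conjugation.

**Step 7**
Reactants: 14 (4R)-4-benzyl-1,3-oxazolidin-2-one; 15 methyl 4-chloro-4-oxobutanoate
Product: 16 methyl 4-[(4R)-4-benzyl-2-oxo-1,3-oxazolidin-3-yl]-4-oxobutanoate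
Conditions: n-BuLi, THF, −78 °C; then 15, −78 to 0 °C
Reagents that add atoms: none
Why: N-Acylation of the lithiated oxazolidinone by the acid chloride (preparation of an Evans imide) should be much faster than attack on the methyl ester.

**Step 8**
Reactants: 16 methyl 4-[(4R)-4-benzyl-2-oxo-1,3-oxazolidin-3-yl]-4-oxobutanoate; 13 (3E,7Z)-7-{[(tert-butyldiphenylsilyl)oxy]methyl}-8-iodo-3-methylocta-3,7-dienal
Product: 19 (4R)-4-benzyl-3-{(2S,3R)-2-[(2E,6Z)-6-{[(tert-butyldiphenylsilyl)oxy]methyl}-7-iodo-2-methylhepta-2,6-dien-1-yl]-5-oxooxolane-3-carbonyl}-1,3-oxazolidin-2-one, via boron enolate 17 (not isolated), via aldol adduct 18 (not isolated)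
Conditions: 16, Bu2BOTf, Et3N, CH2Cl2, −78 to 0 °C; 13, −78 to 0 °C; pH 7 buffer, MeOH, H2O2, 0 °C; then PPTS (cat.), CH2Cl2, rt
Reagents that add atoms: none
Why: Evans syn-aldol reaction: the Z-boron enolate 17 should add to the aldehyde through a Zimmerman–Traxler chair on the enolate face not shielded by the benzyl group of the (R)-auxiliary, which sets C7 (R) and C8 (S), and the C8 hydroxyl of 18 should then lactonize onto the methyl ester so that C6 and C9 stand trans on the five-membered ring.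

**Step 9**
Reactants: 19 (4R)-4-benzyl-3-{(2S,3R)-2-[(2E,6Z)-6-{[(tert-butyldiphenylsilyl)oxy]methyl}-7-iodo-2-methylhepta-2,6-dien-1-yl]-5-oxooxolane-3-carbonyl}-1,3-oxazolidin-2-one
Product: 20 (4S,5S)-5-[(2E,6Z)-6-{[(tert-butyldiphenylsilyl)oxy]methyl}-7-iodo-2-methylhepta-2,6-dien-1-yl]-4-(hydroxymethyl)oxolan-2-one
Conditions: NaBH4, THF/H2O (4:1), 0 °C
Reagents that add atoms: none
Why: Borohydride reduction of the activated exocyclic imide carbonyl (reductive removal of the Evans auxiliary) should be faster than reduction of the γ-lactone and touches no stereocenter, the change of the C7 descriptor being due only to the new priorities.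

**Step 10**
Reactants: 20 (4S,5S)-5-[(2E,6Z)-6-{[(tert-butyldiphenylsilyl)oxy]methyl}-7-iodo-2-methylhepta-2,6-dien-1-yl]-4-(hydroxymethyl)oxolan-2-one
Product: 21 (2S,3R)-2-[(2E,6Z)-6-{[(tert-butyldiphenylsilyl)oxy]methyl}-7-iodo-2-methylhepta-2,6-dien-1-yl]-5-oxooxolane-3-carbaldehyde
Conditions: Dess–Martin periodinane, NaHCO3, CH2Cl2, 0 °C; used at once
Reagents that add atoms: none
Why: Dess–Martin oxidation is neutral, so the aldehyde should form without epimerization at C7 and without β-elimination of the lactone oxygen at C8.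

**Step 11**
Reactants: 21 (2S,3R)-2-[(2E,6Z)-6-{[(tert-butyldiphenylsilyl)oxy]methyl}-7-iodo-2-methylhepta-2,6-dien-1-yl]-5-oxooxolane-3-carbaldehyde
Product: 23 (6R,7S,8S)-15-[(tert-butyldiphenylsilyl)oxy]-6-hydroxygermacra-1(10)E,4Z-dien-12,8-olide, via alkenylchromium dichloride 22 (not isolated)
Conditions: CrCl2 (10 equiv), NiCl2 (0.1 equiv), degassed DMSO, rt; 21 added by syringe pump, final 0.003 M
Reagents that add atoms: none
Why: CrCl2 should reduce NiCl2 to zerovalent nickel, which inserts into the C5–iodine bond with retention, and transmetalation to trivalent chromium gives 22, which adds to the C6 aldehyde (Nozaki–Hiyama–Kishi reaction run as a macrocyclization, whose closest precedent is the closure of ten-membered germacranolide rings from iodoalkene aldehydes). The ten-membered carbocycle is closed in the 10-exo-trig mode at the aldehyde carbon. Because the Z-iodoalkene (iodine cis to C15–O) keeps its geometry, C3 and C6 end trans across C4=C5, as the germacradiene ring requires. The new stereocenter C6 is controlled by C7: the forming ring holds C5 anti to the C7–C8 bond, and in the Felkin–Anh arrangement C5 should add to the Re face of the aldehyde and give the 6R carbinol with O6 syn to O8. The step needs the aldehyde to react in the presence of the lactone carbonyl and of an epimerizable C7 carrying a β-acyloxy group, which the carbonyl-selective and non-basic alkenylchromium secures, and it needs ring closure to outrun oligomerization, which high dilution and the rigid trans-lactone with two trisubstituted alkenes should favour.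

**Step 12**
Reactants: 23 (6R,7S,8S)-15-[(tert-butyldiphenylsilyl)oxy]-6-hydroxygermacra-1(10)E,4Z-dien-12,8-olide
Product: 24 (6R,7R,8S)-15-[(tert-butyldiphenylsilyl)oxy]-6-[(triethylsilyl)oxy]germacra-1(10)E,4Z-dien-12,8-olide
Conditions: TESOTf, 2,6-lutidine, CH2Cl2, −78 °C
Reagents that add atoms: triethylsilyl trifluoromethanesulfonate CC[Si](CC)(CC)OS(=O)(=O)C(F)(F)F
Why: Silylation with the silyl triflate and a hindered pyridine base (protection as triethylsilyl ether) should be fast at −78 °C and never generates a free C6 alkoxide that could attack the lactone carbonyl.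

**Step 13**
Reactants: 24 (6R,7R,8S)-15-[(tert-butyldiphenylsilyl)oxy]-6-[(triethylsilyl)oxy]germacra-1(10)E,4Z-dien-12,8-olide
Product: 27 (6R,7R,8S)-15-[(tert-butyldiphenylsilyl)oxy]-6-[(triethylsilyl)oxy]germacra-1(10)E,4Z,11(13)-trien-12,8-olide, via Mannich base 25 (not isolated), via ammonium iodide 26 (not isolated)
Conditions: LiN(iPr)2, THF, −78 °C; CH2=NMe2+ I−, −78 °C to rt; MeI, CH2Cl2, rt; NaHCO3, EtOAc/H2O, rt
Reagents that add atoms: N,N-dimethylmethyleneiminium iodide (Eschenmoser's salt) C=[N+](C)C.[I-]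
Why: Mannich reaction of the lithium lactone enolate with Eschenmoser's salt, N-methylation and Hofmann elimination (α-methylenation of a lactone) should create the exocyclic C11=C13 bond; the C11 center of 25 is lost again, and C7 is not part of the enolate.

**Step 14**
Reactants: 27 (6R,7R,8S)-15-[(tert-butyldiphenylsilyl)oxy]-6-[(triethylsilyl)oxy]germacra-1(10)E,4Z,11(13)-trien-12,8-olide
Product: 28 (6R,7S,8S)-15-[(tert-butyldiphenylsilyl)oxy]-6-hydroxygermacra-1(10)E,4Z,11(13)-trien-12,8-olide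
Conditions: HF·pyridine, pyridine, THF, 0 °C
Reagents that add atoms: none
Why: Pyridine-buffered hydrogen fluoride should cleave the secondary triethylsilyl ether well before the primary tert-butyldiphenylsilyl ether (selective desilylation) and is not acidic enough to start transannular cyclization of the 1,5-diene.

**Step 15**
Reactants: 29 [(tert-butyldimethylsilyl)oxy]acetaldehyde; 30 ethyl 2-(triphenylphosphoranylidene)propanoate
Product: 31 ethyl (2E)-4-[(tert-butyldimethylsilyl)oxy]-2-methylbut-2-enoate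
Conditions: CH2Cl2, rt
Reagents that add atoms: none
Why: Wittig olefination with a stabilized α-methyl ylide should give the E-trisubstituted enoate, the ester group trans to the CH2O carbon.

**Step 16**
Reactants: 31 ethyl (2E)-4-[(tert-butyldimethylsilyl)oxy]-2-methylbut-2-enoate
Product: 32 (2E)-4-[(tert-butyldimethylsilyl)oxy]-2-methylbut-2-enoic acid
Conditions: LiOH, THF/MeOH/H2O, 0 °C to rt; then 1 M HCl to pH 4, 0 °C
Reagents that add atoms: lithium hydroxide [Li+].[OH-]
Why: Saponification of the ethyl ester with LiOH should leave the primary silyl ether and the alkene geometry intact.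

**Step 17**
Reactants: 28 (6R,7S,8S)-15-[(tert-butyldiphenylsilyl)oxy]-6-hydroxygermacra-1(10)E,4Z,11(13)-trien-12,8-olide; 32 (2E)-4-[(tert-butyldimethylsilyl)oxy]-2-methylbut-2-enoic acid
Product: 34 (6R,7R,8S)-15-[(tert-butyldiphenylsilyl)oxy]-6-{[(2E)-4-[(tert-butyldimethylsilyl)oxy]-2-methylbut-2-enoyl]oxy}germacra-1(10)E,4Z,11(13)-trien-12,8-olide, via mixed anhydride 33 (not isolated)
Conditions: 32, 2,4,6-trichlorobenzoyl chloride, Et3N, THF, rt; then 28, DMAP, toluene, rt
Reagents that add atoms: none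
Why: Yamaguchi esterification: the mixed anhydride 33 should acylate the hindered secondary allylic C6 hydroxyl via the acylpyridinium ion with retention at C6, and the E-acid is the stable geometric isomer, so it should not isomerize.

**Step 18**
Reactants: 34 (6R,7R,8S)-15-[(tert-butyldiphenylsilyl)oxy]-6-{[(2E)-4-[(tert-butyldimethylsilyl)oxy]-2-methylbut-2-enoyl]oxy}germacra-1(10)E,4Z,11(13)-trien-12,8-olide
Product: 35 (6R,7R,8S)-15-hydroxy-6-{[(2E)-4-hydroxy-2-methylbut-2-enoyl]oxy}germacra-1(10)E,4Z,11(13)-trien-12,8-olide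
Conditions: HF·pyridine (excess), pyridine, THF, 0 °C to rt
Reagents that add atoms: none
Why: Pyridine-buffered hydrogen fluoride should remove both silyl ethers (global desilylation) under conditions that should not cause acyl migration from O6 to O15, lactone migration or transannular cyclization.

**Compound list**

1 | tert-butyl(but-3-yn-1-yloxy)dimethylsilane | C#CCCO[Si](C)(C)C(C)(C)C | starting material
2 | oxirane (ethylene oxide) | C1CO1 | starting material
3 | [(1E)-4-[(tert-butyldimethylsilyl)oxy]-2-methylbut-1-en-1-yl]dimethylalumane | C[Al](C)/C=C(\C)CCO[Si](C)(C)C(C)(C)C | intermediate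
4 | lithium butyl[(1E)-4-[(tert-butyldimethylsilyl)oxy]-2-methylbut-1-en-1-yl]dimethylaluminate | [Li+].CCCC[Al-](C)(C)/C=C(\C)CCO[Si](C)(C)C(C)(C)C | intermediate
5 | (3E)-6-[(tert-butyldimethylsilyl)oxy]-4-methylhex-3-en-1-ol | OCC/C=C(\C)CCO[Si](C)(C)C(C)(C)C | intermediate
6 | tert-butyl{[(3E)-6-bromo-3-methylhex-3-en-1-yl]oxy}dimethylsilane | BrCC/C=C(\C)CCO[Si](C)(C)C(C)(C)C | intermediate
7 | prop-2-yn-1-ol | C#CCO | starting material
8 | bromo[(3E)-6-[(tert-butyldimethylsilyl)oxy]-4-methylhex-3-en-1-yl]magnesium | Br[Mg]CC/C=C(\C)CCO[Si](C)(C)C(C)(C)C | intermediate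
9 | 4-[(3E)-6-[(tert-butyldimethylsilyl)oxy]-4-methylhex-3-en-1-yl]-2,5-dihydro-1,2-oxamagnesole (cyclic alkenylmagnesium alkoxide, drawn as the monomer) | [Mg]1OCC(CC/C=C(\C)CCO[Si](C)(C)C(C)(C)C)=C1 | intermediate
10 | (2Z,5E)-8-[(tert-butyldimethylsilyl)oxy]-2-(iodomethylidene)-6-methyloct-5-en-1-ol | CC(C)(C)[Si](C)(C)OCC/C(C)=C/CC/C(CO)=C/I | intermediate
11 | tert-butyl{[(2Z,5E)-8-[(tert-butyldimethylsilyl)oxy]-2-(iodomethylidene)-6-methyloct-5-en-1-yl]oxy}diphenylsilane | CC(C)(C)[Si](C)(C)OCC/C(C)=C/CC/C(CO[Si](c1ccccc1)(c1ccccc1)C(C)(C)C)=C/I | intermediate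
12 | (3E,7Z)-7-{[(tert-butyldiphenylsilyl)oxy]methyl}-8-iodo-3-methylocta-3,7-dien-1-ol | OCC/C(C)=C/CC/C(CO[Si](c1ccccc1)(c1ccccc1)C(C)(C)C)=C/I | intermediate
13 | (3E,7Z)-7-{[(tert-butyldiphenylsilyl)oxy]methyl}-8-iodo-3-methylocta-3,7-dienal | O=CC/C(C)=C/CC/C(CO[Si](c1ccccc1)(c1ccccc1)C(C)(C)C)=C/I | intermediate
14 | (4R)-4-benzyl-1,3-oxazolidin-2-one | O=C1N[C@H](Cc2ccccc2)CO1 | starting material
15 | methyl 4-chloro-4-oxobutanoate | COC(=O)CCC(Cl)=O | starting material
16 | methyl 4-[(4R)-4-benzyl-2-oxo-1,3-oxazolidin-3-yl]-4-oxobutanoate | COC(=O)CCC(=O)N1[C@H](Cc2ccccc2)COC1=O | intermediate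
17 | dibutylboron Z-enolate of 16 | CCCCB(CCCC)O/C(=C\CC(=O)OC)N1[C@H](Cc2ccccc2)COC1=O | intermediate
18 | methyl (3R,4S,6E,10Z)-3-[(4R)-4-benzyl-2-oxo-1,3-oxazolidine-3-carbonyl]-10-{[(tert-butyldiphenylsilyl)oxy]methyl}-4-hydroxy-11-iodo-6-methylundeca-6,10-dienoate | COC(=O)C[C@@H](C(=O)N1[C@H](Cc2ccccc2)COC1=O)[C@@H](O)C/C(C)=C/CC/C(CO[Si](c1ccccc1)(c1ccccc1)C(C)(C)C)=C/I | intermediate
19 | (4R)-4-benzyl-3-{(2S,3R)-2-[(2E,6Z)-6-{[(tert-butyldiphenylsilyl)oxy]methyl}-7-iodo-2-methylhepta-2,6-dien-1-yl]-5-oxooxolane-3-carbonyl}-1,3-oxazolidin-2-one | O=C1C[C@@H](C(=O)N2[C@H](Cc3ccccc3)COC2=O)[C@H](C/C(C)=C/CC/C(CO[Si](c2ccccc2)(c2ccccc2)C(C)(C)C)=C/I)O1 | intermediate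
20 | (4S,5S)-5-[(2E,6Z)-6-{[(tert-butyldiphenylsilyl)oxy]methyl}-7-iodo-2-methylhepta-2,6-dien-1-yl]-4-(hydroxymethyl)oxolan-2-one | O=C1C[C@@H](CO)[C@H](C/C(C)=C/CC/C(CO[Si](c2ccccc2)(c2ccccc2)C(C)(C)C)=C/I)O1 | intermediate
21 | (2S,3R)-2-[(2E,6Z)-6-{[(tert-butyldiphenylsilyl)oxy]methyl}-7-iodo-2-methylhepta-2,6-dien-1-yl]-5-oxooxolane-3-carbaldehyde | O=C1C[C@@H](C=O)[C@H](C/C(C)=C/CC/C(CO[Si](c2ccccc2)(c2ccccc2)C(C)(C)C)=C/I)O1 | intermediate
22 | alkenylchromium dichloride from 21 (CrCl2 group in place of iodine at C5) | O=C1C[C@@H](C=O)[C@H](C/C(C)=C/CC/C(CO[Si](c2ccccc2)(c2ccccc2)C(C)(C)C)=C/[Cr](Cl)Cl)O1 | intermediate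
23 | (6R,7S,8S)-15-[(tert-butyldiphenylsilyl)oxy]-6-hydroxygermacra-1(10)E,4Z-dien-12,8-olide | C1C(=O)O[C@H]2C/C(C)=C/CC/C(CO[Si](c3ccccc3)(c3ccccc3)C(C)(C)C)=C/[C@@H](O)[C@H]12 | intermediate
24 | (6R,7R,8S)-15-[(tert-butyldiphenylsilyl)oxy]-6-[(triethylsilyl)oxy]germacra-1(10)E,4Z-dien-12,8-olide | C1C(=O)O[C@H]2C/C(C)=C/CC/C(CO[Si](c3ccccc3)(c3ccccc3)C(C)(C)C)=C/[C@@H](O[Si](CC)(CC)CC)[C@H]12 | intermediate
25 | (6R,7R,8S)-15-[(tert-butyldiphenylsilyl)oxy]-13-(dimethylamino)-6-[(triethylsilyl)oxy]germacra-1(10)E,4Z-dien-12,8-olide (C11 epimers, C11 left open) | CN(C)CC1C(=O)O[C@H]2C/C(C)=C/CC/C(CO[Si](c3ccccc3)(c3ccccc3)C(C)(C)C)=C/[C@@H](O[Si](CC)(CC)CC)[C@H]12 | intermediate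
26 | N-methyl quaternary ammonium iodide of 25 | C[N+](C)(C)CC1C(=O)O[C@H]2C/C(C)=C/CC/C(CO[Si](c3ccccc3)(c3ccccc3)C(C)(C)C)=C/[C@@H](O[Si](CC)(CC)CC)[C@H]12.[I-] | intermediate
27 | (6R,7R,8S)-15-[(tert-butyldiphenylsilyl)oxy]-6-[(triethylsilyl)oxy]germacra-1(10)E,4Z,11(13)-trien-12,8-olide | C=C1C(=O)O[C@H]2C/C(C)=C/CC/C(CO[Si](c3ccccc3)(c3ccccc3)C(C)(C)C)=C/[C@@H](O[Si](CC)(CC)CC)[C@H]12 | intermediate
28 | (6R,7S,8S)-15-[(tert-butyldiphenylsilyl)oxy]-6-hydroxygermacra-1(10)E,4Z,11(13)-trien-12,8-olide | C=C1C(=O)O[C@H]2C/C(C)=C/CC/C(CO[Si](c3ccccc3)(c3ccccc3)C(C)(C)C)=C/[C@@H](O)[C@H]12 | intermediate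
29 | [(tert-butyldimethylsilyl)oxy]acetaldehyde | O=CCO[Si](C)(C)C(C)(C)C | starting material
30 | ethyl 2-(triphenylphosphoranylidene)propanoate | CCOC(=O)C(C)=P(c1ccccc1)(c1ccccc1)c1ccccc1 | starting material
31 | ethyl (2E)-4-[(tert-butyldimethylsilyl)oxy]-2-methylbut-2-enoate | CCOC(=O)/C(C)=C/CO[Si](C)(C)C(C)(C)C | intermediate
32 | (2E)-4-[(tert-butyldimethylsilyl)oxy]-2-methylbut-2-enoic acid | OC(=O)/C(C)=C/CO[Si](C)(C)C(C)(C)C | intermediate
33 | (2E)-4-[(tert-butyldimethylsilyl)oxy]-2-methylbut-2-enoic 2,4,6-trichlorobenzoic anhydride | O=C(OC(=O)/C(C)=C/CO[Si](C)(C)C(C)(C)C)c1c(Cl)cc(Cl)cc1Cl | intermediate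
34 | (6R,7R,8S)-15-[(tert-butyldiphenylsilyl)oxy]-6-{[(2E)-4-[(tert-butyldimethylsilyl)oxy]-2-methylbut-2-enoyl]oxy}germacra-1(10)E,4Z,11(13)-trien-12,8-olide | C=C1C(=O)O[C@H]2C/C(C)=C/CC/C(CO[Si](c3ccccc3)(c3ccccc3)C(C)(C)C)=C/[C@@H](OC(=O)/C(C)=C/CO[Si](C)(C)C(C)(C)C)[C@H]12 | intermediate
35 | (6R,7R,8S)-15-hydroxy-6-{[(2E)-4-hydroxy-2-methylbut-2-enoyl]oxy}germacra-1(10)E,4Z,11(13)-trien-12,8-olide (CNP0344932.1) | C=C1C(=O)O[C@H]2C/C(C)=C/CC/C(CO)=C/[C@@H](OC(=O)/C(C)=C/CO)[C@H]12 | target

**Totals**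

Total step count: 18. Longest linear sequence: 15 steps (steps 1–6, 8–14, 17 and 18).

**Steps most likely to fail**

1. Step 11. The alkenylchromium may add to the aldehyde with poor or reversed facial selectivity at C6, and intermolecular coupling may compete with ring closure. The fallback sets out from 21 and corrects C6 by inversion instead of by addition-face control. The ring closure is run as in step 11 and the (6S)-alcohol F1 is treated with chloroacetic acid, PPh3 and DIAD in toluene at 0 °C (Mitsunobu reaction, inversion at C6) to give the (6R)-chloroacetate F2. Thiourea and NaHCO3 in EtOH at 40 °C should then remove the chloroacetyl group under near-neutral conditions and give 23, where the route is rejoined.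

2. Step 3. The alkylmagnesium 8 may be protonated by the acetylenic C–H of the propargyl alkoxide, and carbomagnesiation by a functionalized primary Grignard reagent may be slow and incomplete. The fallback sets out from bromide 6 and builds the Z-iodoalkene by syn-silylformylation instead of anti-carbometalation. LiC≡CH·H2NCH2CH2NH2 in DMSO at rt should give the terminal alkyne F3. Silylformylation (PhMe2SiH, CO 20 atm, Rh4(CO)12 cat., Et3N, benzene, 100 °C) should add silicon to the terminal carbon and the formyl group to the internal carbon on the same side, giving the Z-silyl enal F4. NaBH4 in MeOH at 0 °C should give the silyl allylic alcohol F5, and iododesilylation with N-iodosuccinimide in MeCN at 0 °C, which proceeds with retention, should give 10, where the route is rejoined.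

3. Step 13. The hindered lactone enolate may be captured sluggishly by the iminium salt, and the quaternization/elimination stage may move the new double bond into the ring. The fallback sets out from 24 and uses an aldol/dehydration sequence instead of the Mannich/Hofmann sequence. LiN(iPr)2 in THF at −78 °C followed by gaseous formaldehyde should give the α-hydroxymethyl lactone F6. MsCl and Et3N in CH2Cl2 at 0 °C should give the mesylate F7, and DBU at rt should eliminate it to 27, where the route is rejoined.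

**Further compounds**

F1 | step 11 | (6S,7S,8S)-15-[(tert-butyldiphenylsilyl)oxy]-6-hydroxygermacra-1(10)E,4Z-dien-12,8-olide (C6 epimer of 23) | C1C(=O)O[C@H]2C/C(C)=C/CC/C(CO[Si](c3ccccc3)(c3ccccc3)C(C)(C)C)=C/[C@H](O)[C@H]12
F2 | step 11 | (6R,7R,8S)-15-[(tert-butyldiphenylsilyl)oxy]-6-(chloroacetoxy)germacra-1(10)E,4Z-dien-12,8-olide | C1C(=O)O[C@H]2C/C(C)=C/CC/C(CO[Si](c3ccccc3)(c3ccccc3)C(C)(C)C)=C/[C@@H](OC(=O)CCl)[C@H]12
F3 | step 3 | tert-butyldimethyl{[(3E)-3-methyloct-3-en-7-yn-1-yl]oxy}silane | C#CCC/C=C(\C)CCO[Si](C)(C)C(C)(C)C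
F4 | step 3 | (2Z,5E)-8-[(tert-butyldimethylsilyl)oxy]-2-{[dimethyl(phenyl)silyl]methylidene}-6-methyloct-5-enal | O=C/C(=C\[Si](C)(C)c1ccccc1)CC/C=C(\C)CCO[Si](C)(C)C(C)(C)C
F5 | step 3 | (2Z,5E)-8-[(tert-butyldimethylsilyl)oxy]-2-{[dimethyl(phenyl)silyl]methylidene}-6-methyloct-5-en-1-ol | OC/C(=C\[Si](C)(C)c1ccccc1)CC/C=C(\C)CCO[Si](C)(C)C(C)(C)C
F6 | step 13 | (6R,7R,8S)-15-[(tert-butyldiphenylsilyl)oxy]-13-hydroxy-6-[(triethylsilyl)oxy]germacra-1(10)E,4Z-dien-12,8-olide (C11 epimers, C11 left open) | OCC1C(=O)O[C@H]2C/C(C)=C/CC/C(CO[Si](c3ccccc3)(c3ccccc3)C(C)(C)C)=C/[C@@H](O[Si](CC)(CC)CC)[C@H]12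
F7 | step 13 | 13-methanesulfonate of F6 | CS(=O)(=O)OCC1C(=O)O[C@H]2C/C(C)=C/CC/C(CO[Si](c3ccccc3)(c3ccccc3)C(C)(C)C)=C/[C@@H](O[Si](CC)(CC)CC)[C@H]12
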